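**Plan**
- Retrosynthesis: remove the two phenol benzyl groups, then cut the ArCH2–C(=O)Ar bond of the central deoxybenzoin; in the resulting monomer cut the aryl–C(=O) bond to the 2,6-dimethoxybenzoyl group, the ring–CHO bond and the C–Br bond.
- Enabling feature: the two pentasubstituted rings are constitutionally identical. Each carries, in the same order, 2,6-dimethoxybenzoyl, OH, H, CH3, OCH3 and one exocyclic carbon, which is CH2 on one ring and C=O on the other. Both halves are therefore one aldehyde at two oxidation levels.
- Key event: this single aldehyde is dimerised. One copy becomes, via its N-tosylhydrazone, an aryldiazomethane (benzyl donor) that inserts into the formyl C–H bond of the second copy (acyl donor), giving CH2–C(=O) directly.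
- Forward order: 4-methoxy-3-methylphenol → ortho-bromination → benzyl ether → formylation between Br and OMe → acetal → Br/Li exchange and aroylation to the benzophenone aldehyde → dimerisation → hydrogenolysis. No ring is formed; the chain is joined in the penultimate step.
- Stereochemistry: the target has no stereocentre and no stereogenic double bond, so nothing has to be set.

Key step: step 6

Remark: the target is achiral, so "single enantiomer" is read as the compound itself; 4-methoxy-3-methylphenol and 2,6-dimethoxybenzoyl chloride are taken as purchasable.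

**Step 1**
Reactants: 1 4-methoxy-3-methylphenol
Product: 2 2-bromo-4-methoxy-5-methylphenol
Conditions: NBS (1.0 equiv), MeCN, 0 °C
Reagents that add atoms: N-bromosuccinimide, O=C1CCC(=O)N1Br
Why: Electrophilic aromatic bromination is steered by the free OH (para position blocked by OMe) to the less hindered ortho carbon, para to CH3, and not to the carbon wedged between OH and CH3.

**Step 2**
Reactants: 2 2-bromo-4-methoxy-5-methylphenol
Product: 3 1-(benzyloxy)-2-bromo-4-methoxy-5-methylbenzene
Conditions: BnBr, K2CO3, DMF, rt
Reagents that add atoms: benzyl bromide, BrCc1ccccc1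
Why: Williamson ether synthesis should give a phenol protecting group that is stable to LDA, n-BuLi, acid and carbonate at 110 °C and is removed at the end under neutral conditions.

**Step 3**
Reactants: 3 1-(benzyloxy)-2-bromo-4-methoxy-5-methylbenzene
Product: 5 3-(benzyloxy)-2-bromo-6-methoxy-5-methylbenzaldehyde, via [3-(benzyloxy)-2-bromo-6-methoxy-5-methylphenyl]lithium 4 (not isolated)
Conditions: LDA (1.1 equiv), THF, −78 °C; DMF, −78 → 0 °C; 1 M HCl
Reagents that add atoms: N,N-dimethylformamide, CN(C)C=O
Why: Directed ortho-metalation with a lithium amide should remove the most acidic ring proton, the one flanked by Br and OMe (the other ring H lies between OBn and CH3), as in simple bromo(methoxy)arenes, and the aryllithium, kept at −78 °C so that LiBr is not lost, is formylated by DMF.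

**Step 4**
Reactants: 5 3-(benzyloxy)-2-bromo-6-methoxy-5-methylbenzaldehyde
Product: 6 2-[3-(benzyloxy)-2-bromo-6-methoxy-5-methylphenyl]-1,3-dioxolane
Conditions: ethylene glycol, p-TsOH (cat.), toluene, reflux, Dean–Stark
Reagents that add atoms: ethylene glycol, OCCO
Why: Acid-catalysed acetalisation with azeotropic removal of water masks the formyl group for the organolithium step; the benzyl ether is stable to these conditions.

**Step 5**
Reactants: 6 2-[3-(benzyloxy)-2-bromo-6-methoxy-5-methylphenyl]-1,3-dioxolane; 7 2,6-dimethoxybenzoyl chloride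
Product: 10 3-(benzyloxy)-2-(2,6-dimethoxybenzoyl)-6-methoxy-5-methylbenzaldehyde, via [6-(benzyloxy)-2-(1,3-dioxolan-2-yl)-3-methoxy-4-methylphenyl]lithium 8 (not isolated), via [6-(benzyloxy)-2-(1,3-dioxolan-2-yl)-3-methoxy-4-methylphenyl](2,6-dimethoxyphenyl)methanone 9 (not isolated)
Conditions: n-BuLi (1.05 equiv), THF, −78 °C; 7 (1.2 equiv), −78 → 0 °C; then 2 M HCl, THF, rt
Reagents that add atoms: water, O
Why: Bromine–lithium exchange followed by acylation of the aryllithium with the acid chloride should stop at the ketone, because the benzophenone formed carries four ortho substituents and resists a second addition, and the acidic work-up hydrolyses the dioxolane to the aldehyde.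

**Step 6**
Reactants: 10 3-(benzyloxy)-2-(2,6-dimethoxybenzoyl)-6-methoxy-5-methylbenzaldehyde (two molecules, 2.0 equiv in total)
Product: 13 1,2-bis[3-(benzyloxy)-2-(2,6-dimethoxybenzoyl)-6-methoxy-5-methylphenyl]ethan-1-one, via N′-[(E)-[3-(benzyloxy)-2-(2,6-dimethoxybenzoyl)-6-methoxy-5-methylphenyl]methylidene]-4-methylbenzenesulfonohydrazide 11 (not isolated), via [6-(benzyloxy)-2-(diazomethyl)-3-methoxy-4-methylphenyl](2,6-dimethoxyphenyl)methanone 12 (not isolated)
Conditions: TsNHNH2 (1.0 equiv, i.e. 0.5 equiv per 10), 4 Å MS, 1,4-dioxane, 60 °C; then Cs2CO3 (1.5 equiv), 110 °C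
Reagents that add atoms: none
Why: Half of 10 condenses at its formyl group with the sulfonyl hydrazide to give 11; carbonate deprotonates 11 and Bamford–Stevens loss of p-toluenesulfinate releases the aryldiazomethane 12, whose nucleophilic carbon adds to the formyl carbon of the remaining 10, and the adduct then undergoes a 1,2-hydride shift with loss of N2 to give the benzyl aryl ketone. The closest known reaction type is the base-mediated coupling of aryl aldehyde N-tosylhydrazones with aromatic aldehydes to deoxybenzoins (aldehyde homologation by aryldiazomethanes, a formal formyl C–H insertion). No ring is closed and no stereocentre is formed. The step needs chemoselectivity for CHO over the diaryl ketones, which is secured because each ketone is flanked by four ortho substituents (OBn and the exocyclic carbon on one ring, two OMe on the other) and should be inert to hydrazone formation, to attack by 12 and to ring closure of 11 onto it. It needs hydride rather than aryl migration or epoxide closure after the addition, which the aprotic medium and the poorly migrating, aroyl-substituted aryl group should favour. Cross- versus homo-coupling selectivity does not arise, because both partners derive from the same aldehyde and only one union is possible.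

**Step 7**
Reactants: 13 1,2-bis[3-(benzyloxy)-2-(2,6-dimethoxybenzoyl)-6-methoxy-5-methylphenyl]ethan-1-one
Product: 14 acredinone B, 1,2-bis[2-(2,6-dimethoxybenzoyl)-3-hydroxy-6-methoxy-5-methylphenyl]ethan-1-one
Conditions: H2 (1 atm), 10% Pd/C, EtOAc, rt
Reagents that add atoms: none
Why: Hydrogenolysis of the two aryl benzyl ethers under neutral conditions should leave the di-ortho-substituted ketones untouched and avoids the acid or base that could trigger aldol or cyclisation of the 1,2-diacylbenzene and 1,5-diketone units.

**Compound list**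
1 | 4-methoxy-3-methylphenol | COc1ccc(O)cc1C | starting material
2 | 2-bromo-4-methoxy-5-methylphenol | COc1cc(Br)c(O)cc1C | intermediate
3 | 1-(benzyloxy)-2-bromo-4-methoxy-5-methylbenzene | COc1cc(Br)c(OCc2ccccc2)cc1C | intermediate
4 | [3-(benzyloxy)-2-bromo-6-methoxy-5-methylphenyl]lithium | COc1c(C)cc(OCc2ccccc2)c(Br)c1[Li] | intermediate
5 | 3-(benzyloxy)-2-bromo-6-methoxy-5-methylbenzaldehyde | COc1c(C)cc(OCc2ccccc2)c(Br)c1C=O | intermediate
6 | 2-[3-(benzyloxy)-2-bromo-6-methoxy-5-methylphenyl]-1,3-dioxolane | COc1c(C)cc(OCc2ccccc2)c(Br)c1C1OCCO1 | intermediate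
7 | 2,6-dimethoxybenzoyl chloride | COc1cccc(OC)c1C(Cl)=O | starting material
8 | [6-(benzyloxy)-2-(1,3-dioxolan-2-yl)-3-methoxy-4-methylphenyl]lithium | COc1c(C)cc(OCc2ccccc2)c([Li])c1C1OCCO1 | intermediate
9 | [6-(benzyloxy)-2-(1,3-dioxolan-2-yl)-3-methoxy-4-methylphenyl](2,6-dimethoxyphenyl)methanone | COc1cccc(OC)c1C(=O)c1c(OCc2ccccc2)cc(C)c(OC)c1C1OCCO1 | intermediate
10 | 3-(benzyloxy)-2-(2,6-dimethoxybenzoyl)-6-methoxy-5-methylbenzaldehyde | COc1cccc(OC)c1C(=O)c1c(OCc2ccccc2)cc(C)c(OC)c1C=O | intermediate
11 | N′-[(E)-[3-(benzyloxy)-2-(2,6-dimethoxybenzoyl)-6-methoxy-5-methylphenyl]methylidene]-4-methylbenzenesulfonohydrazide | COc1cccc(OC)c1C(=O)c1c(OCc2ccccc2)cc(C)c(OC)c1/C=N/NS(=O)(=O)c1ccc(C)cc1 | intermediate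
12 | [6-(benzyloxy)-2-(diazomethyl)-3-methoxy-4-methylphenyl](2,6-dimethoxyphenyl)methanone | COc1cccc(OC)c1C(=O)c1c(OCc2ccccc2)cc(C)c(OC)c1C=[N+]=[N-] | intermediate
13 | 1,2-bis[3-(benzyloxy)-2-(2,6-dimethoxybenzoyl)-6-methoxy-5-methylphenyl]ethan-1-one | COc1cccc(OC)c1C(=O)c1c(OCc2ccccc2)cc(C)c(OC)c1CC(=O)c1c(OC)c(C)cc(OCc2ccccc2)c1C(=O)c1c(OC)cccc1OC | intermediate
14 | acredinone B, 1,2-bis[2-(2,6-dimethoxybenzoyl)-3-hydroxy-6-methoxy-5-methylphenyl]ethan-1-one | COc1cccc(OC)c1C(=O)c1c(O)cc(C)c(OC)c1CC(=O)c1c(OC)c(C)cc(O)c1C(=O)c1c(OC)cccc1OC | target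

**Step count and risks**
Total step count: 7. Longest linear sequence: 7 steps (1 → 14); 7 enters in step 5 and both halves of the target come from 10.

Steps most likely to fail:

1. Step 6. The bimolecular addition of the di-ortho-substituted diazo carbon to the di-ortho-substituted formyl group may be slower than unimolecular decay of the diazo compound (carbene formation with capture by the neighbouring ketone oxygen, or azine formation). Carbonate may also induce an intramolecular Cannizzaro–Tishchenko-type hydride transfer from the formyl group to the neighbouring ketone, or enolisation and aldol closure of the product, and aryl migration may compete with hydride migration. The fallback sets out from 10 and comes back at 13. NaBH4 in MeOH/THF at 0 °C should reduce only the formyl group of 10 to give the benzylic alcohol F1, and SOCl2 converts it into the benzylic chloride F2. Zinc dust with LiCl in THF inserts into F2 to give the ketone-tolerant benzylic zinc chloride F3, which adds to the formyl group of a second equivalent of 10 to give the racemic secondary alcohol F4. Dess–Martin oxidation of F4 gives 13.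

2. Step 5. Attack of the di-ortho-substituted aryllithium on the di-ortho-substituted acid chloride may be so retarded sterically that protonation or butylation of the aryllithium wins. The fallback sets out from 6 and comes back at 9. The aryllithium 8, generated as in step 5, is added to the smaller electrophile 2,6-dimethoxybenzaldehyde to give the racemic benzhydrol F5. Dess–Martin oxidation of F5 gives the ketone acetal 9, which is hydrolysed with 2 M HCl in THF, as in the work-up of step 5, to give 10.

3. Step 3. Deprotonation may occur at the ring position next to OBn or at the benzylic OCH2, and LiBr may be lost from the aryllithium to an aryne if the temperature rises. The fallback sets out from 3 and comes back at 10, replacing steps 3 to 5.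
   - Bromine–lithium exchange of 3 (n-BuLi, THF, −78 °C) and DMF quench give the aldehyde F6.
   - The formyl group of F6 is masked in the flask by addition of lithium N,N,N′-trimethylethylenediamide. n-BuLi then lithiates the only ring position ortho to the masked formyl carbon, which is also ortho to OMe. Quench with methyl chloroformate and aqueous work-up give the formyl ester F7.
   - 2,6-Dimethoxyphenyllithium F8 (from 1,3-dimethoxybenzene and n-BuLi) adds to the formyl group of F7, and the alkoxide closes onto the ester to give the racemic 3-arylphthalide F9.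
   - LiAlH4 reduces F9 to the racemic diol F10, and Swern oxidation of both hydroxyl groups gives 10.

**Further compounds**
F1 | step 6 | [6-(benzyloxy)-2-(hydroxymethyl)-3-methoxy-4-methylphenyl](2,6-dimethoxyphenyl)methanone | COc1cccc(OC)c1C(=O)c1c(OCc2ccccc2)cc(C)c(OC)c1CO
F2 | step 6 | [6-(benzyloxy)-2-(chloromethyl)-3-methoxy-4-methylphenyl](2,6-dimethoxyphenyl)methanone | COc1cccc(OC)c1C(=O)c1c(OCc2ccccc2)cc(C)c(OC)c1CCl
F3 | step 6 | {[3-(benzyloxy)-2-(2,6-dimethoxybenzoyl)-6-methoxy-5-methylphenyl]methyl}zinc chloride | COc1cccc(OC)c1C(=O)c1c(OCc2ccccc2)cc(C)c(OC)c1C[Zn]Cl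
F4 | step 6 | racemic 1,2-bis[3-(benzyloxy)-2-(2,6-dimethoxybenzoyl)-6-methoxy-5-methylphenyl]ethan-1-ol | COc1cccc(OC)c1C(=O)c1c(OCc2ccccc2)cc(C)c(OC)c1CC(O)c1c(OC)c(C)cc(OCc2ccccc2)c1C(=O)c1c(OC)cccc1OC
F5 | step 5 | racemic [6-(benzyloxy)-2-(1,3-dioxolan-2-yl)-3-methoxy-4-methylphenyl](2,6-dimethoxyphenyl)methanol | COc1cccc(OC)c1C(O)c1c(OCc2ccccc2)cc(C)c(OC)c1C1OCCO1
F6 | step 3 | 2-(benzyloxy)-5-methoxy-4-methylbenzaldehyde | COc1cc(C=O)c(OCc2ccccc2)cc1C
F7 | step 3 | methyl 3-(benzyloxy)-2-formyl-6-methoxy-5-methylbenzoate | COC(=O)c1c(OC)c(C)cc(OCc2ccccc2)c1C=O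
F8 | step 3 | 2,6-dimethoxyphenyllithium | COc1cccc(OC)c1[Li]
F9 | step 3 | racemic 4-(benzyloxy)-3-(2,6-dimethoxyphenyl)-7-methoxy-6-methyl-2-benzofuran-1(3H)-one | COc1cccc(OC)c1C1OC(=O)c2c(OC)c(C)cc(OCc3ccccc3)c12
F10 | step 3 | racemic [2-(benzyloxy)-6-(hydroxymethyl)-5-methoxy-4-methylphenyl](2,6-dimethoxyphenyl)methanol | COc1cccc(OC)c1C(O)c1c(OCc2ccccc2)cc(C)c(OC)c1CO
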